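The plan cuts the C3–C4 bond of the 2,8-dioxabicyclo[3.2.1]octane together with the C1–O2 ketal bond. In the forward sense, dirhodium-catalysed loss of nitrogen from an acyclic diazo ester (C4) that carries the C1 ketone, the preset C5 carbinol centre and the complete side chain gives a six-membered carbonyl ylide, which adds ethyl glyoxylate (C3 and O2) across C4 and C1. One operation thus forms C3–C4, closes two rings and sets C1, C3 and C4. It exploits the fact that C1, O2, C3, C4 and the C4 oxygen of the core form a latent 1,3-dioxolane; acid then moves the ketal bridge from O4 to O5.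

Key step: step 12

Assumption: (S,S)-ProPhenol is taken as the ligand antipode that sends the diazo ester to the Re face of the keto group in step 10; if the sense proves opposite, the (R,R)-ligand is used with no other change.

Step 1
Reactants: 1 (R)-4-benzyl-3-propanoyloxazolidin-2-one; 2 benzyl bromide
Product: 4 (R)-4-benzyl-3-[(S)-2-methyl-3-phenylpropanoyl]oxazolidin-2-one, via sodium Z-enolate 3 (not isolated)
Conditions: NaN(SiMe3)2, THF, −78 °C; then 2, −78 → 0 °C
Reagents that add atoms: none
Why: Evans asymmetric alkylation, in which the chelated Z-enolate 3 is benzylated on the face opposite the benzyl group of the auxiliary, which sets the (S) methyl-bearing centre of the side chain.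

Step 2
Reactants: 4 (R)-4-benzyl-3-[(S)-2-methyl-3-phenylpropanoyl]oxazolidin-2-one
Product: 5 (S)-2-methyl-3-phenylpropan-1-ol
Conditions: LiBH4, H2O (1 equiv), Et2O, 0 °C
Reagents that add atoms: none
Why: Reductive cleavage of the N-acyloxazolidinone by hydride attack on the exocyclic carbonyl should release the primary alcohol without touching the stereocentre and return the auxiliary.

Step 3
Reactants: 5 (S)-2-methyl-3-phenylpropan-1-ol
Product: 6 (S)-2-methyl-3-phenylpropanal
Conditions: Dess–Martin periodinane, CH2Cl2, 0 °C → rt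
Reagents that add atoms: none
Why: Dess–Martin oxidation is neutral and non-enolising, so the α-stereocentre should survive if 6 is used at once.

Step 4
Reactants: 6 (S)-2-methyl-3-phenylpropanal; 7 isopropenylmagnesium bromide
Product: 8 (4S)-2,4-dimethyl-5-phenylpent-1-en-3-ol (both C3 epimers)
Conditions: THF, −78 °C; aq NH4Cl
Reagents that add atoms: none
Why: Grignard addition to the aldehyde at low temperature, the new carbinol centre being formed as a mixture that is of no consequence because step 5 destroys it.

Step 5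
Reactants: 8 (4S)-2,4-dimethyl-5-phenylpent-1-en-3-ol; 9 triethyl orthoacetate
Product: 11 ethyl (4E,6S)-4,6-dimethyl-7-phenylhept-4-enoate, via ketene acetal 10 (not isolated)
Conditions: EtCO2H (cat), neat 9, 140 °C, EtOH distilled off
Reagents that add atoms: none
Why: Johnson–Claisen rearrangement, in which 10 reacts through a chair transition state with the CH(CH3)CH2Ph group equatorial, so the carbinol carbon becomes an E-trisubstituted alkene, the two-carbon ester unit is added and the (S) centre is untouched.

Step 6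
Reactants: 11 ethyl (4E,6S)-4,6-dimethyl-7-phenylhept-4-enoate
Product: 12 (4E,6S)-N-methoxy-N,4,6-trimethyl-7-phenylhept-4-enamide
Conditions: MeNHOMe·HCl, i-PrMgCl, THF, −20 °C
Reagents that add atoms: N,O-dimethylhydroxylamine hydrochloride, CNOC.Cl
Why: Aminolysis of the ester by the magnesium amide made in the flask gives the N-methoxy-N-methylamide needed for a single acyl substitution.

Step 7
Reactants: 12 (4E,6S)-N-methoxy-N,4,6-trimethyl-7-phenylhept-4-enamide; 13 vinylmagnesium bromide
Product: 14 (6E,8S)-6,8-dimethyl-9-phenylnona-1,6-dien-3-one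
Conditions: THF, 0 °C; quench into cold 1 M HCl
Reagents that add atoms: none
Why: Ketone synthesis from an N-methoxy-N-methylamide and a Grignard reagent reliably stops after one addition, and the cold acidic quench should prevent conjugate addition of the liberated amine to the enone.

Step 8
Reactants: 14 (6E,8S)-6,8-dimethyl-9-phenylnona-1,6-dien-3-one; 15 ethyl 1,3-dithiane-2-carboxylate
Product: 16 ethyl 2-[(6E,8S)-6,8-dimethyl-3-oxo-9-phenylnon-6-en-1-yl]-1,3-dithiane-2-carboxylate
Conditions: KOt-Bu (10 mol %), THF, 0 °C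
Reagents that add atoms: none
Why: Base-catalysed Michael addition of the acidic dithiane C–H, a soft acyl-anion equivalent of ethyl glyoxylate, to the unhindered vinyl ketone installs C5 at the ketone oxidation level together with its carboxylate.

Step 9
Reactants: 16 ethyl 2-[(6E,8S)-6,8-dimethyl-3-oxo-9-phenylnon-6-en-1-yl]-1,3-dithiane-2-carboxylate
Product: 17 ethyl (8E,10S)-8,10-dimethyl-2,5-dioxo-11-phenylundec-8-enoate
Conditions: PhI(OCOCF3)2, MeCN–H2O (9:1), 0 °C
Reagents that add atoms: water, O
Why: Oxidative dithioacetal hydrolysis is fast at sulfur at 0 °C and should leave the isolated trisubstituted alkene and both carbonyl groups untouched while unveiling the α-keto ester.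

Step 10
Reactants: 17 ethyl (8E,10S)-8,10-dimethyl-2,5-dioxo-11-phenylundec-8-enoate; 18 ethyl diazoacetate
Product: 19 diethyl (3R)-2-diazo-3-hydroxy-3-[(6E,8S)-6,8-dimethyl-3-oxo-9-phenylnon-6-en-1-yl]butanedioate
Conditions: (S,S)-ProPhenol (10 mol %), Bu2Mg (20 mol %), cis-cyclopentane-1,2-diol (10 mol %), THF, −20 °C
Reagents that add atoms: none
Why: Proposed new method: enantioselective aldol-type addition of the diazo ester to the α-keto ester carbonyl, in which one magnesium of the dinuclear catalyst formed from Bu2Mg and ProPhenol deprotonates 18 while the other binds the 1,2-dicarbonyl unit of 17 as a five-membered chelate, so that the C4–C5 bond forms inside the chiral pocket on the Re face of the keto group and sets the (R) carbinol centre, the dialkyl ketone being less electrophilic and non-chelating; the closest known reaction types are the enantioselective addition of diazoacetates to aldehydes under the same catalyst and the amidine-catalysed racemic addition of diazoacetates to α-keto esters.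

Step 11
Reactants: 19 diethyl (3R)-2-diazo-3-hydroxy-3-[(6E,8S)-6,8-dimethyl-3-oxo-9-phenylnon-6-en-1-yl]butanedioate
Product: 20 diethyl (3R)-2-diazo-3-[(6E,8S)-6,8-dimethyl-3-oxo-9-phenylnon-6-en-1-yl]-3-[(trimethylsilyl)oxy]butanedioate
Conditions: N-(trimethylsilyl)imidazole, CH2Cl2, rt
Reagents that add atoms: N-(trimethylsilyl)imidazole, C[Si](C)(C)n1ccnc1
Why: O-Silylation of the hindered tertiary alcohol by a powerful neutral silyl donor leaves the diazo ester and the ketone untouched and blocks hemiketal formation between the C5 hydroxyl and the C1 ketone.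

Step 12
Reactants: 20 diethyl (3R)-2-diazo-3-[(6E,8S)-6,8-dimethyl-3-oxo-9-phenylnon-6-en-1-yl]-3-[(trimethylsilyl)oxy]butanedioate; 21 ethyl glyoxylate
Product: 23 triethyl (1S,2R,5S,7S)-5-[(3E,5S)-3,5-dimethyl-6-phenylhex-3-en-1-yl]-2-[(trimethylsilyl)oxy]-6,8-dioxabicyclo[3.2.1]octane-1,2,7-tricarboxylate, via carbonyl ylide 22 (not isolated)
Conditions: Rh2(OAc)4 (2 mol %), 21 (5 equiv, freshly distilled), PhMe, 80 °C, slow addition of 20
Reagents that add atoms: none
Why: Rh2(OAc)4 induces loss of N2 from 20 and places electrophilic carbene character on C4, which is captured by a lone pair of the C1 ketone oxygen, closing the six-membered ring O–C1–C7–C6–C5–C4 (attack exo to the Rh=C bond) to give ylide 22. Ylide 22 then adds 21 in a concerted suprafacial [3+2] cycloaddition that closes the five-membered 1,3-dioxolane ring and with it the bridged bicycle; the closest known reaction type is the dirhodium-catalysed tandem carbonyl ylide formation–cycloaddition of δ-keto-α-diazo esters with aldehydes. Regioselectivity (aldehyde carbon C3 to C4, aldehyde oxygen to C1) follows from the polarisation of the dipole, whose ester-stabilised carbanionic end is C4 and whose oxocarbenium-like end is C1. C1 and C4 are set together as the bridgeheads and their absolute sense is controlled by C5, since the glyoxylate should approach the ylide face anti to the C5 trimethylsilyloxy group, which leaves that oxygen syn to the one-atom oxygen bridge as the later ketal migration requires. C3 is set by the exo orientation of the glyoxylate ester, away from the C5–C6–C7 bridge. The step needs six-ring ylide formation to outrun 1,2-migration and attack on the remote trisubstituted alkene, which the proximity of the ketone, the fully substituted silylated C5 and the excess of dipolarophile should secure.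

Step 13
Reactants: 23 triethyl (1S,2R,5S,7S)-5-[(3E,5S)-3,5-dimethyl-6-phenylhex-3-en-1-yl]-2-[(trimethylsilyl)oxy]-6,8-dioxabicyclo[3.2.1]octane-1,2,7-tricarboxylate
Product: 25 triethyl (1S,3S,4S,5R)-1-[(3E,5S)-3,5-dimethyl-6-phenylhex-3-en-1-yl]-4-hydroxy-2,8-dioxabicyclo[3.2.1]octane-3,4,5-tricarboxylate, via desilylated hydroxy cycloadduct 24 (not isolated)
Conditions: HCl (1.25 M in EtOH), rt → 40 °C
Reagents that add atoms: none
Why: Acid-catalysed transketalisation, in which the silyl group is lost and the bond from C1 to the oxygen on C4 opens reversibly and recloses onto the C5 hydroxyl on the same face, should give the thermodynamically preferred 2,8-dioxabicyclo[3.2.1]octane with retention at C1 and no change at C3, C4 or C5, while dilute HCl in ethanol should spare the alkene and cannot scramble ethyl esters.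

Step 14
Reactants: 25 triethyl (1S,3S,4S,5R)-1-[(3E,5S)-3,5-dimethyl-6-phenylhex-3-en-1-yl]-4-hydroxy-2,8-dioxabicyclo[3.2.1]octane-3,4,5-tricarboxylate
Product: 27 (1S,3S,4S,5R)-1-[(3E,5S)-3,5-dimethyl-6-phenylhex-3-en-1-yl]-4-hydroxy-2,8-dioxabicyclo[3.2.1]octane-3,4,5-tricarboxylic acid, via tripotassium tricarboxylate 26 (not isolated)
Conditions: KOH, EtOH–H2O, 70 °C; then aq HCl to pH 2
Reagents that add atoms: potassium hydroxide, [K+].[OH-]
Why: Saponification of the three ethyl esters followed by acidification should give the triacid, since the ketal, the tertiary alcohol and the alkene are stable to hydroxide and C3, whose equatorial carboxylate is the thermodynamic one, no longer epimerises once it is a carboxylate.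

Compound list
1 | (R)-4-benzyl-3-propanoyloxazolidin-2-one | CCC(=O)N1[C@H](Cc2ccccc2)COC1=O | starting material
2 | benzyl bromide | BrCc1ccccc1 | starting material
3 | sodium (Z)-1-[(R)-4-benzyl-2-oxooxazolidin-3-yl]prop-1-en-1-olate | C/C=C(\[O-])N1[C@H](Cc2ccccc2)COC1=O.[Na+] | intermediate
4 | (R)-4-benzyl-3-[(S)-2-methyl-3-phenylpropanoyl]oxazolidin-2-one | C[C@@H](Cc1ccccc1)C(=O)N1[C@H](Cc2ccccc2)COC1=O | intermediate
5 | (S)-2-methyl-3-phenylpropan-1-ol | C[C@@H](Cc1ccccc1)CO | intermediate
6 | (S)-2-methyl-3-phenylpropanal | C[C@@H](Cc1ccccc1)C=O | intermediate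
7 | isopropenylmagnesium bromide | CC(=C)[Mg]Br | starting material
8 | (4S)-2,4-dimethyl-5-phenylpent-1-en-3-ol, both C3 epimers | C=C(C)C(O)[C@@H](C)Cc1ccccc1 | intermediate
9 | triethyl orthoacetate | CCOC(C)(OCC)OCC | starting material
10 | (4S)-3-[(1-ethoxyethenyl)oxy]-2,4-dimethyl-5-phenylpent-1-ene (ketene acetal) | C=C(OCC)OC(C(C)=C)[C@@H](C)Cc1ccccc1 | intermediate
11 | ethyl (4E,6S)-4,6-dimethyl-7-phenylhept-4-enoate | C[C@@H](Cc1ccccc1)/C=C(\C)CCC(=O)OCC | intermediate
12 | (4E,6S)-N-methoxy-N,4,6-trimethyl-7-phenylhept-4-enamide | C[C@@H](Cc1ccccc1)/C=C(\C)CCC(=O)N(C)OC | intermediate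
13 | vinylmagnesium bromide | C=C[Mg]Br | starting material
14 | (6E,8S)-6,8-dimethyl-9-phenylnona-1,6-dien-3-one | C[C@@H](Cc1ccccc1)/C=C(\C)CCC(=O)C=C | intermediate
15 | ethyl 1,3-dithiane-2-carboxylate | CCOC(=O)C1SCCCS1 | starting material
16 | ethyl 2-[(6E,8S)-6,8-dimethyl-3-oxo-9-phenylnon-6-en-1-yl]-1,3-dithiane-2-carboxylate | C[C@@H](Cc1ccccc1)/C=C(\C)CCC(=O)CCC1(C(=O)OCC)SCCCS1 | intermediate
17 | ethyl (8E,10S)-8,10-dimethyl-2,5-dioxo-11-phenylundec-8-enoate | C[C@@H](Cc1ccccc1)/C=C(\C)CCC(=O)CCC(=O)C(=O)OCC | intermediate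
18 | ethyl diazoacetate | CCOC(=O)C=[N+]=[N-] | starting material
19 | diethyl (3R)-2-diazo-3-hydroxy-3-[(6E,8S)-6,8-dimethyl-3-oxo-9-phenylnon-6-en-1-yl]butanedioate | C[C@@H](Cc1ccccc1)/C=C(\C)CCC(=O)CC[C@@](C(=O)OCC)(O)C(=[N+]=[N-])C(=O)OCC | intermediate
20 | diethyl (3R)-2-diazo-3-[(6E,8S)-6,8-dimethyl-3-oxo-9-phenylnon-6-en-1-yl]-3-[(trimethylsilyl)oxy]butanedioate | C[C@@H](Cc1ccccc1)/C=C(\C)CCC(=O)CC[C@@](C(=O)OCC)(O[Si](C)(C)C)C(=[N+]=[N-])C(=O)OCC | intermediate
21 | ethyl glyoxylate | CCOC(=O)C=O | starting material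
22 | (5R)-2-[(3E,5S)-3,5-dimethyl-6-phenylhex-3-en-1-yl]-5,6-bis(ethoxycarbonyl)-5-[(trimethylsilyl)oxy]-4,5-dihydro-3H-pyran-1-ium-6-ide (cyclic carbonyl ylide) | C[C@@H](Cc1ccccc1)/C=C(\C)CCC1=[O+][C-](C(=O)OCC)[C@](C(=O)OCC)(O[Si](C)(C)C)CC1 | intermediate
23 | triethyl (1S,2R,5S,7S)-5-[(3E,5S)-3,5-dimethyl-6-phenylhex-3-en-1-yl]-2-[(trimethylsilyl)oxy]-6,8-dioxabicyclo[3.2.1]octane-1,2,7-tricarboxylate | C[C@@H](Cc1ccccc1)/C=C(\C)CC[C@@]12CC[C@@](C(=O)OCC)(O[Si](C)(C)C)[C@](O1)(C(=O)OCC)[C@@H](C(=O)OCC)O2 | intermediate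
24 | triethyl (1S,2R,5S,7S)-5-[(3E,5S)-3,5-dimethyl-6-phenylhex-3-en-1-yl]-2-hydroxy-6,8-dioxabicyclo[3.2.1]octane-1,2,7-tricarboxylate | C[C@@H](Cc1ccccc1)/C=C(\C)CC[C@@]12CC[C@@](C(=O)OCC)(O)[C@](O1)(C(=O)OCC)[C@@H](C(=O)OCC)O2 | intermediate
25 | triethyl (1S,3S,4S,5R)-1-[(3E,5S)-3,5-dimethyl-6-phenylhex-3-en-1-yl]-4-hydroxy-2,8-dioxabicyclo[3.2.1]octane-3,4,5-tricarboxylate | C[C@@H](Cc1ccccc1)/C=C(\C)CC[C@@]12CC[C@@](C(=O)OCC)(O1)[C@](O)(C(=O)OCC)[C@@H](C(=O)OCC)O2 | intermediate
26 | tripotassium (1S,3S,4S,5R)-1-[(3E,5S)-3,5-dimethyl-6-phenylhex-3-en-1-yl]-4-hydroxy-2,8-dioxabicyclo[3.2.1]octane-3,4,5-tricarboxylate | C[C@@H](Cc1ccccc1)/C=C(\C)CC[C@@]12CC[C@@](C(=O)[O-])(O1)[C@](O)(C(=O)[O-])[C@@H](C(=O)[O-])O2.[K+].[K+].[K+] | intermediate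
27 | (1S,3S,4S,5R)-1-[(3E,5S)-3,5-dimethyl-6-phenylhex-3-en-1-yl]-4-hydroxy-2,8-dioxabicyclo[3.2.1]octane-3,4,5-tricarboxylic acid | C[C@@H](Cc1ccccc1)/C=C(\C)CC[C@@]12CC[C@@](C(=O)O)(O1)[C@](O)(C(=O)O)[C@@H](C(=O)O)O2 | target

Total step count: 14
Longest linear sequence: 14 steps (1 → 27; all other partners are commercial)

Steps most likely to fail

Step 10 (Proposed new method). What may go wrong: weak enantiofacial discrimination at the α-keto ester carbonyl, or loss of catalyst turnover to enolisation and intramolecular aldol condensation of the 1,4-dicarbonyl unit. The fallback uses known chemistry, sets out from 17 and comes back at 19. Compound 17 and ethyl diazoacetate 18 are combined under catalytic DBU in MeCN, the known amidine-catalysed aldol-type addition, which proceeds without control at the new centre. This should give 19 together with its C3 epimer, diethyl (3S)-2-diazo-3-hydroxy-3-[(6E,8S)-6,8-dimethyl-3-oxo-9-phenylnon-6-en-1-yl]butanedioate F1. The two diastereomers are separated by preparative chromatography on a chiral stationary phase, and 19 re-enters at step 11.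

Step 12. What may go wrong: loss of π-facial control at the ylide, with the glyoxylate approaching syn to the C5 silyloxy group, and collapse of the ylide by internal proton transfer before it is captured. The fallback redesigns the control element instead of the conditions; it sets out from 19 and comes back at 24. Compound 19 is silylated with TBSOTf and 2,6-lutidine in CH2Cl2 at −78 °C to give the tert-butyldimethylsilyl ether F2, so that facial shielding no longer rests on a group of about the size of the neighbouring ester. The same Rh2(OAc)4 and glyoxylate treatment should then give the silyl-protected cycloadduct F3. Removal of the silyl group with HF·pyridine in THF gives 24, which continues through the acid treatment of step 13.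

Step 13. What may go wrong: an unfavourable or slowly established ketal equilibrium, leaving 24 beside 25, and acid-induced migration of the side-chain double bond on long exposure. The fallback changes the order and the medium; it sets out from 23 and comes back at 27. Compound 23 is saponified first (KOH, EtOH–H2O, 70 °C, which also removes the silyl ether) to the tripotassium salt F4 of the unrearranged hydroxy triacid, and acidification gives the free hydroxy triacid F5. The ketal migration is then run last on this unprotected acid in dilute aqueous HCl–dioxane at 40 °C, a medium too weakly acidic to protonate the alkene, and should give 27 directly.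

Further compounds
F1 | step 10 | diethyl (3S)-2-diazo-3-hydroxy-3-[(6E,8S)-6,8-dimethyl-3-oxo-9-phenylnon-6-en-1-yl]butanedioate | C[C@@H](Cc1ccccc1)/C=C(\C)CCC(=O)CC[C@](C(=O)OCC)(O)C(=[N+]=[N-])C(=O)OCC
F2 | step 12 | diethyl (3R)-3-[(tert-butyldimethylsilyl)oxy]-2-diazo-3-[(6E,8S)-6,8-dimethyl-3-oxo-9-phenylnon-6-en-1-yl]butanedioate | C[C@@H](Cc1ccccc1)/C=C(\C)CCC(=O)CC[C@@](C(=O)OCC)(O[Si](C)(C)C(C)(C)C)C(=[N+]=[N-])C(=O)OCC
F3 | step 12 | triethyl (1S,2R,5S,7S)-2-[(tert-butyldimethylsilyl)oxy]-5-[(3E,5S)-3,5-dimethyl-6-phenylhex-3-en-1-yl]-6,8-dioxabicyclo[3.2.1]octane-1,2,7-tricarboxylate | C[C@@H](Cc1ccccc1)/C=C(\C)CC[C@@]12CC[C@@](C(=O)OCC)(O[Si](C)(C)C(C)(C)C)[C@](O1)(C(=O)OCC)[C@@H](C(=O)OCC)O2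
F4 | step 13 | tripotassium (1S,2R,5S,7S)-5-[(3E,5S)-3,5-dimethyl-6-phenylhex-3-en-1-yl]-2-hydroxy-6,8-dioxabicyclo[3.2.1]octane-1,2,7-tricarboxylate | C[C@@H](Cc1ccccc1)/C=C(\C)CC[C@@]12CC[C@@](C(=O)[O-])(O)[C@](O1)(C(=O)[O-])[C@@H](C(=O)[O-])O2.[K+].[K+].[K+]
F5 | step 13 | (1S,2R,5S,7S)-5-[(3E,5S)-3,5-dimethyl-6-phenylhex-3-en-1-yl]-2-hydroxy-6,8-dioxabicyclo[3.2.1]octane-1,2,7-tricarboxylic acid | C[C@@H](Cc1ccccc1)/C=C(\C)CC[C@@]12CC[C@@](C(=O)O)(O)[C@](O1)(C(=O)O)[C@@H](C(=O)O)O2
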